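The readings stem from a simulated flask with made-up constants; scatter was added.

| flask | starting material | solid reagent | temperature | remark | time |
|---|---|---|---|---|---|
| winter | 0.12 M | 0.96 M | 35 °C | run made earlier |  |
| autumn | 0.18 M | 0.96 M | 57 °C | run made earlier |  |
| midnight | 0.24 M | 0.48 M | 35 °C | run made earlier |  |
| oak | 0.24 M | 0.960 M |  | at 25 °C until 6.0 h, from then on at 65 °C | 30 h |
| larch | 0.24 M | 0.960 M |  | at 65 °C throughout | 30 h |

| run | time / h | target / % | side product / % |
|---|---|---|---|
| winter | 3.00 | 8.2 | 64.0 |
| winter | 8.00 | 13.4 | 67.0 |
| winter | 15.0 | 14.0 | 67.9 |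
| winter | 25.0 | 14.4 | 67.8 |
| autumn | 1.00 | 4.4 | 72.5 |
| autumn | 2.50 | 8.5 | 78.4 |
| autumn | 5.00 | 8.3 | 78.8 |
| autumn | 8.00 | 8.9 | 78.3 |
| midnight | 3.00 | 7.8 | 64.6 |
| midnight | 8.00 | 12.8 | 67.0 |
| midnight | 15.0 | 14.0 | 68.3 |
| midnight | 25.0 | 14.1 | 68.6 |

(readings scatter by 0.3 percentage points)

- the flask that ends with the higher share of target in all that became target or side product or isomer of the product, or "neither" when 2 percentage points or less lies between them (oak / larch / neither)
- share of target in all that became target or side product or isomer of the product, oak
- share of target in all that became target or side product or isomer of the product, larch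

- solid, in amounts per volume of the solution: solid reagent
- the analysis behind the earlier runs scatters by 0.3 percentage points, standard deviation
- candidate steps: starting material -> side product; starting material -> intermediate A; intermediate A <-> intermediate B; coupling partner + intermediate A -> target; intermediate B -> side product; solid reagent <-> coupling partner; target <-> isomer of the product
- at the start none of the solid reagent is in solution

1. The autumn run at 57 °C ends with less target than the winter run at 35 °C (8.9% against 14.4%). My reckoning counts all that is not side product as the product pool, target plus isomer of the product.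

2. The target fraction, target divided by that pool, is 41.0% in the autumn run and 44.7% in the winter run. The pool goes from 32.2% in the winter run to 21.7% in the autumn run. The midnight run, at 35 °C with other charges, ends at 14.1% target, so I read that fall as an effect of temperature. The asked share is this fraction times the pool.

3. Larch runs hotter than the autumn run, so I estimate its ceiling at the autumn reading, 8.9%. My floor for larch repeats the whole fall of the pool once more, giving 6.00%.

4. Oak ends hot, so I take the hot fraction for it. My ceiling for oak is that fraction times the winter pool, 13.2%. Oak starts at 25 °C, colder than the autumn run, so I take the autumn reading as its floor.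

5. The forecast says oak, with 11.3% for oak and 7.2% for larch, on the view that “temperature controls the outcome”. Both values lie inside these brackets.

6. The higher share goes to oak: oak ends at 12.1%, larch at 6.32%.

    starting material → side product (k = 0.500 h⁻¹, Ea = 96.0 kJ mol⁻¹)
    starting material → intermediate A (k = 0.320 h⁻¹, Ea = 100 kJ mol⁻¹)
    intermediate A ⇌ intermediate B (K = 0.300, k = 0.0480 h⁻¹, Ea = 102 kJ mol⁻¹, ΔH = −14.0 kJ mol⁻¹)
    coupling partner + intermediate A → target (k = 4.00 M⁻¹ h⁻¹, Ea = 56.0 kJ mol⁻¹)
    intermediate B → side product (k = 0.170 h⁻¹, Ea = 86.0 kJ mol⁻¹)
    solid reagent ⇌ coupling partner, rate k6*(cs6 - [coupling partner]) while solid is left; crystals form when [coupling partner] > cs6 (solubility = 47.0 mM, k = 1.40 h⁻¹)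
    target ⇌ isomer of the product (K = 1.20, k = 1.60 h⁻¹, Ea = 91.0 kJ mol⁻¹, ΔH = 4.00 kJ mol⁻¹)
    (constants at 25 °C)

Removing the difference in temperature programme lifts larch from 6.32% to 12.1%, so that difference is the main reason for the gap. In oak, the half-life of target by its forward passing into isomer of the product at the first temperature, 0.43 h, is short against 30 h, which is thermodynamic control of that pair. The autumn fraction times oak's final pool gives 12.2%.

7. A neighbour of oak charged with 0.060 M of starting material ends with 68.8% side product, so the fraction gives 12.8%. The computed result is 12.7%.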